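The numbers in the tables are simulated for substances that don't exist; scatter was added.

Which flask ends with the larger share of target, and does the gap between them clear the margin? I reckoned the gap first, because the margin judges it.

| flask | substrate | partner | temperature | remark | time |
|---|---|---|---|---|---|
| birch | 0.061 M | 0.131 M | 95 °C | run made earlier |  |
| maple | 0.094 M | 0.131 M | 106 °C | run made earlier |  |
| oak | 0.073 M | 0.20 M | 95 °C | run made earlier |  |
| Monday's | 0.050 M | 0.250 M | 100 °C |  | 80 d |
| Friday's | 0.073 M | 0.131 M | 100 °C |  | 20 d |

- birch (time / d: target / %, isomer of the product / %, substrate / %): 1.04: 10.9, 1.7, 87.1; 2.00: 19.1, 3.5, 78.1; 4.00: 31.2, 8.2, 59.7; 8.00: 41.7, 21.1, 33.8; 15.0: 52.8, 34.3, 15.5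
- maple (time / d: target / %, isomer of the product / %, substrate / %): 3.00: 47.5, 22.1, 29.4; 6.00: 58.0, 34.5, 9.4; 8.00: 58.9, 37.4, 4.4; 12.0: 58.8, 39.5, 4.1; 15.0: 59.0, 39.9, 0.4
- oak (time / d: target / %, isomer of the product / %, substrate / %): 3.00: 24.5, 6.0, 70.6; 6.00: 35.2, 16.2, 47.1; 8.00: 43.2, 20.9, 37.6; 12.0: 48.3, 29.5, 22.9; 15.0: 53.8, 33.3, 13.7

(scatter of a reading: 1 percentage point)



- the winner by share of target in all that became target or isomer of the product; "neither" if no more than 2 percentage points parts them (Monday's / Friday's / neither)
- share of target in all that became target or isomer of the product, Monday's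
- share of target in all that became target or isomer of the product, Friday's

1. Main step by itself. Substrate going to target gives a share of 100 %, so the question is how far substrate has gone. I counted decades: the logarithm to base ten of charged over remaining. Birch burned 0.0540 /d and maple 0.171 /d. Interpolating the logarithm in temperature gave 0.0912 /d at 100 °C. So Friday's reached 1.82 decades, leaving 1.50 % of its substrate, and Monday's reached 7.30.

2. Add the isomer of the product. It lags, so I took it to come from target. Maple's last reading gives a plateau share of 59.7 %, which is thermodynamic control if this is an equilibrium. Birch at 8.00 d read 66.4 %, above the plateau. I assumed this excess follows the odds of substrate, remaining over converted. The excess per unit of odds is the lag, 0.132, and I assumed it unchanged at 100 °C.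

3. Add the partner. Oak, at birch's temperature with more partner than birch and also more substrate, gave a lag of 0.128 at 8.00 d, so I made no correction.

4. Friday's excess came to 0.2 percentage points, and I set Monday's to nil. That gave 59.7 % for Monday's and 59.9 % for Friday's. The gap is smaller than the 2 points margin, so I expected the two to count as equal.

5. The forecast gave neither, with 59.8 % and 60 %, since “both runs should reach the plateau”. The flasks gave 58.8 % for Monday's and 59.0 % for Friday's, so the answer is neither.

    target ⇌ isomer of the product (K = 0.700, k = 3.90 × 10⁻⁶ /s, Ea = 123 kJ/mol, ΔH = −8.00 kJ/mol)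
    substrate ⇌ intermediate + leaving ligand (K = 0.00250 M, k = 2.50 × 10⁻⁶ /s, Ea = 122 kJ/mol, ΔH = −79.0 kJ/mol)
    partner + intermediate → target (k = 0.0500 /M/s, Ea = 77.0 kJ/mol)
    (constants at 100 °C)

In Friday's, the relaxation half-life of target and isomer of the product, 0.847 d, is shorter than the substrate half-life of 3.30 d from my decades. Friday's 1.43 % of substrate at 20.0 d gives an excess of 0.19 points through the lag, and the gap over Monday's is 0.20 points. Friday's read at 5.0 d held 34.2 % substrate, which gives 6.9 points, and it stood 7.2 points above Monday's.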